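## Retrosynthetic overview

1. Target 28 ⇐ 27 by global MOM removal; 27 ⇐ 3-aryl-4-hydroxycoumarin 25 + 2-methylbut-3-en-2-ol by a new enantioselective C3-prenylation that sets the quaternary centre.
2. 25 ⇐ 23 by kinetic enolate protonation (inverts C4'' to the all-cis triad); 23 ⇐ spiro-epoxide 22 by Lewis-acid ring expansion through a 1,2-acyl shift (key step: five-membered furanone → six-membered lactone).
3. 22 ⇐ aurone 21 ⇐ benzofuran-3-one 20 + aldehyde 4; 20 ⇐ phenol 17 + bromoacetic acid; 17 ⇐ C–H borylation/oxidation of ring A.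
4. Cyclohexene core 14 ⇐ asymmetric [4+2] of chalcone 8 with aryl diene 13; every aromatic ring comes from resorcinol.
5. Ring order: cyclohexene (step 8) → furanone (step 12) → ring-expanded lactone (step 15).

Assumption: the VANOL enantiomer (step 8) and the Trost-ligand enantiomer (step 17) are written as those expected to give the drawn configurations; if a first run shows the opposite sense, the mirror-image ligand is used.

Notation: MOM = CH2OCH3, MOMO = methoxymethoxy. Cyclohexene atoms: C1''(Me)=C2''H–C3''H(ring A)–C4''H(aroyl)–C5''H(aryl)–C6''H2. Rexo = (1S,5R,6S)-6-[2,4-bis(MOMO)benzoyl]-5-[2,4-bis(MOMO)phenyl]-3-methylcyclohex-2-en-1-yl (aroyl trans to both aryl groups). Rcis = its (1S,5R,6R) epimer (all-cis).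

## Route

Step 1
Reactants: 1 resorcinol
Product: 3 2,4-dihydroxybenzaldehyde, via iminium chloride 2 (not isolated)
Conditions: POCl3, DMF, MeCN, −15 → 25 °C; then H2O, 50 °C
Reagents that add atoms: N,N-dimethylformamide, CN(C)C=O; water, O
Why: Vilsmeier–Haack formylation, in which the chloroiminium ion attacks C4 of resorcinol (ortho/para to both hydroxyls) and iminium salt 2 is hydrolysed to the aldehyde.

Step 2
Reactants: 3 2,4-dihydroxybenzaldehyde
Product: 4 2,4-bis(methoxymethoxy)benzaldehyde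
Conditions: MOMCl (2.5 equiv), K2CO3, acetone, reflux
Reagents that add atoms: chloromethyl methyl ether, COCCl
Why: Williamson-type MOM protection of both phenols, the chelated ortho-hydroxyl needing reflux.

Step 3
Reactants: 1 resorcinol; 5 acetic acid
Product: 6 1-(2,4-dihydroxyphenyl)ethanone
Conditions: ZnCl2, AcOH, 140 °C
Reagents that add atoms: none
Why: Nencki reaction (Friedel–Crafts C-acetylation) places the acetyl group at C4, the position activated by both hydroxyls.

Step 4
Reactants: 6 1-(2,4-dihydroxyphenyl)ethanone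
Product: 7 1-[2-hydroxy-4-(methoxymethoxy)phenyl]ethanone
Conditions: MOMCl (1.1 equiv), K2CO3, acetone, 0 → 25 °C
Reagents that add atoms: chloromethyl methyl ether, COCCl
Why: the 2-OH is locked in a hydrogen bond to the ketone, so one equivalent of MOMCl alkylates only the 4-OH (selective Williamson-type protection).

Step 5
Reactants: 7 1-[2-hydroxy-4-(methoxymethoxy)phenyl]ethanone; 4 2,4-bis(methoxymethoxy)benzaldehyde
Product: 8 (E)-3-[2,4-bis(MOMO)phenyl]-1-[2-hydroxy-4-(MOMO)phenyl]prop-2-en-1-one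
Conditions: KOH, EtOH–H2O, 25 °C
Reagents that add atoms: none
Why: Claisen–Schmidt condensation (aldol addition then E1cB dehydration) gives the (E)-chalcone and keeps the 2'-OH free for boron chelation in step 8.

Step 6
Reactants: 1 resorcinol
Product: 9 1,3-bis(methoxymethoxy)benzene
Conditions: NaH, MOMCl, DMF, 0 → 25 °C
Reagents that add atoms: chloromethyl methyl ether, COCCl
Why: Williamson-type MOM protection of both phenoxides, installing the two groups that direct the metalation in step 7.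

Step 7
Reactants: 9 1,3-bis(methoxymethoxy)benzene; 10 3-methylbut-2-enal
Product: 13 1,3-bis(methoxymethoxy)-2-[(1E)-3-methylbuta-1,3-dien-1-yl]benzene, via aryllithium 11 (not isolated), via lithium alkoxide 12 (not isolated)
Conditions: n-BuLi, THF, 0 → 25 °C; 10, −78 → 0 °C; then MsCl, Et3N, 0 → 25 °C
Reagents that add atoms: none
Why: directed ortho-metalation between the two MOM ethers, 1,2-addition to the enal, then mesylation and 1,4-elimination through the doubly stabilised benzylic–allylic cation give the conjugated (E)-aryl diene.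

Step 8
Reactants: 8 (E)-3-[2,4-bis(MOMO)phenyl]-1-[2-hydroxy-4-(MOMO)phenyl]prop-2-en-1-one; 13 1,3-bis(methoxymethoxy)-2-[(1E)-3-methylbuta-1,3-dien-1-yl]benzene
Product: 14 {(1S,2S,6R)-2-[2,6-bis(MOMO)phenyl]-6-[2,4-bis(MOMO)phenyl]-4-methylcyclohex-3-en-1-yl}[2-hydroxy-4-(MOMO)phenyl]methanone
Conditions: (R)-VANOL (1.2 equiv), B(OPh)3 (1.0 equiv), 5 Å MS, PhCF3, 25 °C; 13 (3 equiv); exo isomer separated from endo by chromatography
Reagents that add atoms: none
Why: asymmetric Diels–Alder reaction in which the 2'-hydroxychalcone is bound as a chiral VANOL borate that activates the enone and shields one face; the diene CH2 terminus bonds to the β-carbon (C5''), the E-alkene fixes C4''/C5'' trans, and exo approach of the bulky 2,6-disubstituted aryl gives the 3'',4''-trans adduct (3''S,4''S,5''R).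

Step 9
Reactants: 14 exo adduct with free 2'-OH
Product: 15 {(1S,2S,6R)-2-[2,6-bis(MOMO)phenyl]-6-[2,4-bis(MOMO)phenyl]-4-methylcyclohex-3-en-1-yl}[2,4-bis(MOMO)phenyl]methanone
Conditions: NaH (1.1 equiv), MOMCl, DMF, 0 °C
Reagents that add atoms: chloromethyl methyl ether, COCCl
Why: Williamson-type MOM protection of the chelated phenol removes the last acidic OH before borylation, alkylation and enolate chemistry; the trans,trans ketone is the thermodynamic isomer and cannot be eroded by base.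

Step 10
Reactants: 15 MOM-protected exo adduct
Product: 17 {(1S,2S,6R)-2-[4-hydroxy-2,6-bis(MOMO)phenyl]-6-[2,4-bis(MOMO)phenyl]-4-methylcyclohex-3-en-1-yl}[2,4-bis(MOMO)phenyl]methanone, via aryl boronate 16 (not isolated)
Conditions: [Ir(OMe)(cod)]2 (3 mol %), dtbpy (6 mol %), B2pin2 (1.0 equiv), THF, 70 °C; then NaOH, 30 % H2O2, 0 °C
Reagents that add atoms: bis(pinacolato)diboron, CC1(C)OB(OC1(C)C)B1OC(C)(C)C(C)(C)O1 (boron group of 16); hydrogen peroxide, OO (new oxygen of 17)
Why: sterically controlled iridium-catalysed C–H borylation occurs only at the one aryl C–H with no ortho substituent (para to the cyclohexenyl group on ring A), and oxidation of the C–B bond gives the third oxygen of ring A.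

Step 11
Reactants: 17 ring-A phenol; 18 bromoacetic acid
Product: 19 2-[4-Rexo-3,5-bis(MOMO)phenoxy]acetic acid
Conditions: K2CO3 (3 equiv), DMF, 50 °C; then 1 M HCl to pH 3
Reagents that add atoms: none
Why: Williamson ether synthesis in which the only phenoxide displaces bromide from bromoacetate.

Step 12
Reactants: 19 2-[4-Rexo-3,5-bis(MOMO)phenoxy]acetic acid
Product: 20 5-Rexo-4,6-bis(MOMO)-1-benzofuran-3(2H)-one
Conditions: TFAA (2.2 equiv), 2,6-di-tert-butyl-4-methylpyridine (2.5 equiv), CH2Cl2, −10 → 0 °C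
Reagents that add atoms: none
Why: intramolecular Friedel–Crafts acylation via the mixed trifluoroacetic anhydride closes the five-membered ring onto the carbon ortho to the ether oxygen, which is activated by three oxygen substituents and has a symmetry-equivalent twin, so one regioisomer forms.

Step 13
Reactants: 20 5-Rexo-4,6-bis(MOMO)-1-benzofuran-3(2H)-one; 4 2,4-bis(methoxymethoxy)benzaldehyde
Product: 21 (2Z)-2-[2,4-bis(MOMO)benzylidene]-5-Rexo-4,6-bis(MOMO)-1-benzofuran-3(2H)-one
Conditions: neutral Al2O3, CH2Cl2, 25 °C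
Reagents that add atoms: none
Why: aldol condensation of the C2 methylene of the benzofuranone with the aldehyde gives the thermodynamically favoured (Z)-aurone.

Step 14
Reactants: 21 (Z)-aurone
Product: 22 3'-[2,4-bis(MOMO)phenyl]-5-Rexo-4,6-bis(MOMO)-3H-spiro[1-benzofuran-2,2'-oxiran]-3-one (mixture of epoxide diastereomers)
Conditions: 30 % H2O2, NaOH (cat.), MeOH–THF, 0 → 25 °C
Reagents that add atoms: hydrogen peroxide, OO
Why: Weitz–Scheffer nucleophilic epoxidation, in which hydroperoxide adds only to the electron-poor exocyclic enone and leaves the electron-rich cyclohexene untouched; the epoxide stereocenters need no control because step 15 destroys both.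

Step 15
Reactants: 22 aurone spiro-epoxide
Product: 23 3-[2,4-bis(MOMO)phenyl]-4-hydroxy-5,7-bis(MOMO)-6-Rexo-2H-chromen-2-one
Conditions: Sc(OTf)3 (10 mol %), CH2Cl2, −20 → 0 °C
Reagents that add atoms: none
Why: Lewis-acid ring expansion by 1,2-acyl shift (House–Meinwald/semipinacol type), in which the epoxide opens at the benzylic carbon (cation stabilised by the 2,4-dialkoxyphenyl group), the ring ketone carbon migrates from C2 to that carbon so that C2 becomes the lactone carbonyl, and the six-membered chroman-2,4-dione enolises to the 4-hydroxycoumarin.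

Step 16
Reactants: 23 exo 4-hydroxycoumarin
Product: 25 3-[2,4-bis(MOMO)phenyl]-4-hydroxy-5,7-bis(MOMO)-6-Rcis-2H-chromen-2-one, via dilithium dienolate 24 (not isolated)
Conditions: LiN(iPr)2 (2.3 equiv), THF, −78 → −30 °C; then AcOH (6 equiv), THF, −78 °C
Reagents that add atoms: none
Why: kinetic enolate protonation, in which both flanking aryl groups (C3'' and C5'') of dienolate 24 sit on the same ring face, so the proton reaches C4'' from the open opposite face and the aroyl group ends cis to both aryls (4''R, contra-thermodynamic all-cis triad) while the coumarin is protected as its enolate.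

Step 17
Reactants: 25 all-cis 4-hydroxycoumarin; 26 2-methylbut-3-en-2-ol
Product: 27 (3S)-3-[2,4-bis(MOMO)phenyl]-5,7-bis(MOMO)-3-(3-methylbut-2-en-1-yl)-6-Rcis-2H-chromene-2,4(3H)-dione
Conditions: Pd2(dba)3·CHCl3 (2.5 mol %), (R,R)-ANDEN-phenyl Trost ligand (7.5 mol %), 26 (3 equiv), 4 Å MS, CH2Cl2, 25 °C
Reagents that add atoms: none
Why: Proposed new method: enantioselective dehydrative Tsuji–Trost C3-prenylation of a 3-aryl-4-hydroxycoumarin, in which the acidic enol (pKa about 5) protonates the tertiary allylic alcohol bound to zerovalent palladium, water leaves to give a (1,1-dimethylallyl)palladium cation paired with the planar coumarin enolate, and outer-sphere C-attack at the unsubstituted allyl terminus inside the chiral ligand pocket delivers the linear prenyl group to one enolate face, setting the (3S) quaternary centre without base so the all-cis ketone is not epimerised; the closest known reactions are the palladium-catalysed asymmetric linear prenylation of 3-aryloxindoles and the base-free palladium-catalysed allylation of 1,3-dicarbonyls with allylic alcohols.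

Step 18
Reactants: 27 octa-MOM-protected target
Product: 28 (3S)-6-[(1S,5R,6R)-6-(2,4-dihydroxybenzoyl)-5-(2,4-dihydroxyphenyl)-3-methylcyclohex-2-en-1-yl]-3-(2,4-dihydroxyphenyl)-5,7-dihydroxy-3-(3-methylbut-2-en-1-yl)-2H-chromene-2,4(3H)-dione (CNP0157558.4)
Conditions: HCl (1 M in MeOH), THF, 0 → 25 °C, short reaction time
Reagents that add atoms: none
Why: acid-catalysed acetal exchange with methanol removes all eight MOM groups as dimethoxymethane at or below room temperature, where the prenyl group, the lactone and the all-cis ketone are kinetically stable.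

## Compound list

1 | resorcinol | Oc1cccc(O)c1 | starting material
2 | N-(2,4-dihydroxybenzylidene)-N-methylmethanaminium chloride | C[N+](C)=Cc1ccc(O)cc1O.[Cl-] | intermediate
3 | 2,4-dihydroxybenzaldehyde | O=Cc1ccc(O)cc1O | intermediate
4 | 2,4-bis(methoxymethoxy)benzaldehyde | O=Cc1ccc(OCOC)cc1OCOC | intermediate
5 | acetic acid | CC(=O)O | starting material
6 | 1-(2,4-dihydroxyphenyl)ethanone | CC(=O)c1ccc(O)cc1O | intermediate
7 | 1-[2-hydroxy-4-(methoxymethoxy)phenyl]ethanone | CC(=O)c1ccc(OCOC)cc1O | intermediate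
8 | (E)-3-[2,4-bis(MOMO)phenyl]-1-[2-hydroxy-4-(MOMO)phenyl]prop-2-en-1-one | O=C(/C=C/c1ccc(OCOC)cc1OCOC)c1ccc(OCOC)cc1O | intermediate
9 | 1,3-bis(methoxymethoxy)benzene | COCOc1cccc(OCOC)c1 | intermediate
10 | 3-methylbut-2-enal | CC(C)=CC=O | starting material
11 | [2,6-bis(methoxymethoxy)phenyl]lithium | [Li]c1c(OCOC)cccc1OCOC | intermediate
12 | lithium 1-[2,6-bis(methoxymethoxy)phenyl]-3-methylbut-2-en-1-olate (racemic) | [Li+].[O-]C(C=C(C)C)c1c(OCOC)cccc1OCOC | intermediate
13 | 1,3-bis(methoxymethoxy)-2-[(1E)-3-methylbuta-1,3-dien-1-yl]benzene | C=C(C)/C=C/c1c(OCOC)cccc1OCOC | intermediate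
14 | {(1S,2S,6R)-2-[2,6-bis(MOMO)phenyl]-6-[2,4-bis(MOMO)phenyl]-4-methylcyclohex-3-en-1-yl}[2-hydroxy-4-(MOMO)phenyl]methanone | COCOc1cccc(OCOC)c1[C@H]2C=C(C)C[C@@H](c3ccc(OCOC)cc3OCOC)[C@@H]2C(=O)c4ccc(OCOC)cc4O | intermediate
15 | {(1S,2S,6R)-2-[2,6-bis(MOMO)phenyl]-6-[2,4-bis(MOMO)phenyl]-4-methylcyclohex-3-en-1-yl}[2,4-bis(MOMO)phenyl]methanone | COCOc1cccc(OCOC)c1[C@H]2C=C(C)C[C@@H](c3ccc(OCOC)cc3OCOC)[C@@H]2C(=O)c4ccc(OCOC)cc4OCOC | intermediate
16 | 4-pinacolboryl derivative of 15 (boron para to the cyclohexenyl group on ring A) | COCOc1cc(B5OC(C)(C)C(C)(C)O5)cc(OCOC)c1[C@H]2C=C(C)C[C@@H](c3ccc(OCOC)cc3OCOC)[C@@H]2C(=O)c4ccc(OCOC)cc4OCOC | intermediate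
17 | {(1S,2S,6R)-2-[4-hydroxy-2,6-bis(MOMO)phenyl]-6-[2,4-bis(MOMO)phenyl]-4-methylcyclohex-3-en-1-yl}[2,4-bis(MOMO)phenyl]methanone | COCOc1cc(O)cc(OCOC)c1[C@H]2C=C(C)C[C@@H](c3ccc(OCOC)cc3OCOC)[C@@H]2C(=O)c4ccc(OCOC)cc4OCOC | intermediate
18 | bromoacetic acid | OC(=O)CBr | starting material
19 | 2-[4-Rexo-3,5-bis(MOMO)phenoxy]acetic acid | COCOc1cc(OCC(=O)O)cc(OCOC)c1[C@H]2C=C(C)C[C@@H](c3ccc(OCOC)cc3OCOC)[C@@H]2C(=O)c4ccc(OCOC)cc4OCOC | intermediate
20 | 5-Rexo-4,6-bis(MOMO)-1-benzofuran-3(2H)-one | O=C1COc2cc(OCOC)c([C@H]3C=C(C)C[C@@H](c4ccc(OCOC)cc4OCOC)[C@@H]3C(=O)c5ccc(OCOC)cc5OCOC)c(OCOC)c21 | intermediate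
21 | (2Z)-2-[2,4-bis(MOMO)benzylidene]-5-Rexo-4,6-bis(MOMO)-1-benzofuran-3(2H)-one | O=C1/C(=C/c2ccc(OCOC)cc2OCOC)Oc2cc(OCOC)c([C@H]3C=C(C)C[C@@H](c4ccc(OCOC)cc4OCOC)[C@@H]3C(=O)c5ccc(OCOC)cc5OCOC)c(OCOC)c21 | intermediate
22 | 3'-[2,4-bis(MOMO)phenyl]-5-Rexo-4,6-bis(MOMO)-3H-spiro[1-benzofuran-2,2'-oxiran]-3-one (epoxide diastereomers) | O=C1C6(OC6c2ccc(OCOC)cc2OCOC)Oc2cc(OCOC)c([C@H]3C=C(C)C[C@@H](c4ccc(OCOC)cc4OCOC)[C@@H]3C(=O)c5ccc(OCOC)cc5OCOC)c(OCOC)c21 | intermediate
23 | 3-[2,4-bis(MOMO)phenyl]-4-hydroxy-5,7-bis(MOMO)-6-Rexo-2H-chromen-2-one | OC1=C(c2ccc(OCOC)cc2OCOC)C(=O)Oc2cc(OCOC)c([C@H]3C=C(C)C[C@@H](c4ccc(OCOC)cc4OCOC)[C@@H]3C(=O)c5ccc(OCOC)cc5OCOC)c(OCOC)c21 | intermediate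
24 | dilithium dienolate of 23 (coumarin 4-olate and C4'' ketone enolate) | [Li+].[Li+].[O-]C1=C(c2ccc(OCOC)cc2OCOC)C(=O)Oc2cc(OCOC)c([C@H]3C=C(C)C[C@@H](c4ccc(OCOC)cc4OCOC)C3=C([O-])c5ccc(OCOC)cc5OCOC)c(OCOC)c21 | intermediate
25 | 3-[2,4-bis(MOMO)phenyl]-4-hydroxy-5,7-bis(MOMO)-6-Rcis-2H-chromen-2-one | OC1=C(c2ccc(OCOC)cc2OCOC)C(=O)Oc2cc(OCOC)c([C@H]3C=C(C)C[C@@H](c4ccc(OCOC)cc4OCOC)[C@H]3C(=O)c5ccc(OCOC)cc5OCOC)c(OCOC)c21 | intermediate
26 | 2-methylbut-3-en-2-ol | CC(C)(O)C=C | starting material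
27 | (3S)-3-[2,4-bis(MOMO)phenyl]-5,7-bis(MOMO)-3-(3-methylbut-2-en-1-yl)-6-Rcis-2H-chromene-2,4(3H)-dione | CC(C)=CC[C@@]1(c2ccc(OCOC)cc2OCOC)C(=O)Oc2cc(OCOC)c([C@H]3C=C(C)C[C@@H](c4ccc(OCOC)cc4OCOC)[C@H]3C(=O)c5ccc(OCOC)cc5OCOC)c(OCOC)c2C1=O | intermediate
28 | (3S)-6-[(1S,5R,6R)-6-(2,4-dihydroxybenzoyl)-5-(2,4-dihydroxyphenyl)-3-methylcyclohex-2-en-1-yl]-3-(2,4-dihydroxyphenyl)-5,7-dihydroxy-3-(3-methylbut-2-en-1-yl)-2H-chromene-2,4(3H)-dione | CC(C)=CC[C@@]1(c2ccc(O)cc2O)C(=O)Oc2cc(O)c([C@H]3C=C(C)C[C@@H](c4ccc(O)cc4O)[C@H]3C(=O)c3ccc(O)cc3O)c(O)c2C1=O | target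

## Step count and risks

Total steps: 18. Longest linear sequence: 14 steps (steps 1, 2, 5, 8, 9, 10, 11, 12, 13, 14, 15, 16, 17, 18).

**Step 16 (kinetic protonation to the all-cis ketone).** The dienolate may form slowly at the hindered tertiary carbon, or the quench may give a poor all-cis : trans,trans ratio. Fallback, setting out from 23 and coming back at 25: trap the dienolate with TMSCl to give the bis(trimethylsilyl) derivative F1 (silyl enol ether of the aryl ketone plus O-silylated coumarin) and isolate it without aqueous acid. Then ketonise the neutral enol by slow protodesilylation with citric acid in MeOH at −40 °C. This separates enolate formation from the stereo-determining proton transfer, which then runs on the neutral enol under freely chosen acid, solvent and temperature, and returns 25.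

**Step 17 (the new enantioselective dehydrative prenylation).** Ionisation of the tertiary alcohol by the coumarin may be slow, facial control may be low, or the product may re-ionise. Fallback with known chemistry, setting out from 25 and coming back at 27: alkylate the cesium enolate (Cs2CO3, THF) with prenyl bromide in the presence of Pd(PPh3)4 (5 mol %), a classical achiral Tsuji–Trost allylation in which any O-prenyl isomer re-enters the π-allyl manifold. This gives 27 together with its C3 epimer F2. Because the cyclohexene triad is already enantiopure the two are diastereomers, and 27 is obtained by preparative HPLC rather than by catalyst control.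

**Step 18 (global MOM removal).** Protic acid may cyclise the prenyl group onto a neighbouring phenol or epimerise the all-cis ketone. Fallback, setting out from 27 and coming back at 28: treat 27 with TMSOTf and 2,2'-bipyridyl in MeCN at 0 °C, which transfers each aryl MOM ether into an aryl silyl ether and gives the octakis(trimethylsilyl) ether F3. Hydrolyse F3 with pH 7 buffer to 28. The unmasking then proceeds by silyl transfer and neutral hydrolysis instead of acidolysis.

Further compounds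
F1 | step 16 | bis(trimethylsilyl) derivative of 23 (4-O-TMS coumarin and TMS enol ether of the C4'' ketone) | C[Si](C)(C)OC1=C(c2ccc(OCOC)cc2OCOC)C(=O)Oc2cc(OCOC)c([C@H]3C=C(C)C[C@@H](c4ccc(OCOC)cc4OCOC)C3=C(O[Si](C)(C)C)c5ccc(OCOC)cc5OCOC)c(OCOC)c21
F2 | step 17 | (3R)-epimer of 27 | CC(C)=CC[C@]1(c2ccc(OCOC)cc2OCOC)C(=O)Oc2cc(OCOC)c([C@H]3C=C(C)C[C@@H](c4ccc(OCOC)cc4OCOC)[C@H]3C(=O)c5ccc(OCOC)cc5OCOC)c(OCOC)c2C1=O
F3 | step 18 | octakis(trimethylsilyl) ether of 28 | CC(C)=CC[C@@]1(c2ccc(O[Si](C)(C)C)cc2O[Si](C)(C)C)C(=O)Oc2cc(O[Si](C)(C)C)c([C@H]3C=C(C)C[C@@H](c4ccc(O[Si](C)(C)C)cc4O[Si](C)(C)C)[C@H]3C(=O)c5ccc(O[Si](C)(C)C)cc5O[Si](C)(C)C)c(O[Si](C)(C)C)c2C1=O
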